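The flavanone is cut at C4–C4a of ring C, giving a (3R)-3-aryl-3-aryloxypropanoic acid whose stereocentre comes from Mitsunobu inversion of an (S)-benzylic alcohol. Activating the acid as a trifluoroacetic mixed anhydride lets its acyl carbon attack ring A and close the chromanone in one operation, leaving C2 untouched. The step exploits the symmetry of ring A: with O5 and O7 both methylated, C4a and C8 are mirror images across the C8a–C6 axis, so only the 6-benzyl isomer can form; O5 is freed later via its C4-carbonyl chelate. The precursor carries an electron-poor 4-acetoxyphenyl group at the stereocentre and a benzyl ether on ring D, the C6 benzyl ring.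

Key step: step 8

Remark: C2 of the target is (R) (O1 > aryl > C3 > H); the same priority order holds at the aryl-bearing carbon of every open-chain intermediate, so an inverting etherification needs the (S)-alcohol.

Step 1
Reactants: 1 3,5-dimethoxyphenol
Product: 2 (3,5-dimethoxyphenoxy)tri(propan-2-yl)silane
Conditions: TIPSCl, imidazole, DMF, rt
Reagents that add atoms: chlorotri(propan-2-yl)silane (TIPSCl), CC(C)[Si](Cl)(C(C)C)C(C)C
Why: O-Silylation of a phenol with a bulky silyl chloride gives an aryl silyl ether that resists n-BuLi and is a hindered, poor ligand for lithium, so the carbon between the two methoxy groups remains the only site for the directed metalation that follows.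

Step 2
Reactants: 2 (3,5-dimethoxyphenoxy)tri(propan-2-yl)silane; 3 2-(benzyloxy)benzaldehyde
Product: 5 rac-[2-(benzyloxy)phenyl]{2,6-dimethoxy-4-[tri(propan-2-yl)silyloxy]phenyl}methanol, via aryllithium 4 (not isolated)
Conditions: n-BuLi, THF, 0 °C → rt; then 3, −78 °C → rt; aq. NH4Cl
Reagents that add atoms: none
Why: Directed ortho-metalation followed by 1,2-addition to an aldehyde should work because n-BuLi removes the proton at C4 of 2, the one carbon flanked by two coordinating methoxy groups, while the positions next to the bulky silyloxy group stay untouched; aryllithium 4 then adds to aldehyde 3, and the racemic carbinol centre is removed in step 3.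

Step 3
Reactants: 5 rac-[2-(benzyloxy)phenyl]{2,6-dimethoxy-4-[tri(propan-2-yl)silyloxy]phenyl}methanol
Product: 7 4-[2-(benzyloxy)benzyl]-3,5-dimethoxyphenol, via silyl ether 6 (not isolated)
Conditions: Et3SiH, CF3CO2H, CH2Cl2, 0 °C; evaporate; Bu4NF, THF, 0 °C → rt; aq. NH4Cl
Reagents that add atoms: none
Why: Ionic hydrogenation followed by fluoride desilylation should work because CF3CO2H ionises the diarylcarbinol to a cation stabilised by two ortho methoxy groups, Et3SiH delivers hydride to it, and after removal of the acid Bu4NF cleaves the aryl silyl ether, while the benzyl ether tolerates the brief cold acid.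

Step 4
Reactants: 8 4-(chlorocarbonyl)phenyl acetate (4-acetoxybenzoyl chloride); 9 potassium 3-(tert-butoxy)-3-oxopropanoate
Product: 11 tert-butyl 3-(4-acetoxyphenyl)-3-oxopropanoate, via acylmalonic half-ester 10 (not isolated)
Conditions: MgCl2, Et3N, MeCN, 0 °C → rt; then 1 M HCl, 0 °C
Reagents that add atoms: none
Why: C-Acylation of a magnesium malonate half-ester enolate by an acid chloride, with decarboxylation on acidification (a decarboxylative Claisen-type condensation), should give the β-keto ester because the soft chelated enolate reacts at the acid chloride and not at the aryl acetate.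

Step 5
Reactants: 11 tert-butyl 3-(4-acetoxyphenyl)-3-oxopropanoate
Product: 12 tert-butyl (3S)-3-(4-acetoxyphenyl)-3-hydroxypropanoate
Conditions: RuCl[(S,S)-TsDPEN](p-cymene) (1 mol %), HCO2H/Et3N (5:2), EtOAc, 30 °C
Reagents that add atoms: none
Why: Noyori-type asymmetric transfer hydrogenation of an aryl ketone should set the carbinol as (S) because the (S,S)-TsDPEN ruthenium hydride transfers hydride and proton through its six-membered outer-sphere transition state to the same carbonyl face as in acetophenone → (S)-1-phenylethanol (priority order O > aryl > CH2 unchanged), and both esters are inert to the formate reductant.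

Step 6
Reactants: 7 4-[2-(benzyloxy)benzyl]-3,5-dimethoxyphenol; 12 tert-butyl (3S)-3-(4-acetoxyphenyl)-3-hydroxypropanoate
Product: 14 tert-butyl (3R)-3-(4-acetoxyphenyl)-3-{4-[2-(benzyloxy)benzyl]-3,5-dimethoxyphenoxy}propanoate, via oxyphosphonium salt 13 (not isolated)
Conditions: PPh3, DIAD (slow addition), toluene, 0 °C → rt
Reagents that add atoms: none
Why: Mitsunobu etherification should work because phenol 7 (pKa about 10) protonates the PPh3/DIAD betaine, alcohol 12 is activated as oxyphosphonium salt 13, and the aryloxide displaces Ph3P=O in an SN2 step that inverts the benzylic centre from (S) to (R); the electron-poor acetoxyphenyl ring disfavours ionisation, and the bulky tert-butyl ester, non-polar solvent and low temperature hold back elimination to the cinnamate.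

Step 7
Reactants: 14 tert-butyl (3R)-3-(4-acetoxyphenyl)-3-{4-[2-(benzyloxy)benzyl]-3,5-dimethoxyphenoxy}propanoate
Product: 16 (3R)-3-(4-acetoxyphenyl)-3-{4-[2-(benzyloxy)benzyl]-3,5-dimethoxyphenoxy}propanoic acid, via trimethylsilyl ester 15 (not isolated)
Conditions: TMSOTf, 2,6-lutidine, CH2Cl2, 0 °C → rt; then aq. KH2PO4
Reagents that add atoms: none
Why: Silyl triflate-mediated cleavage of a tert-butyl ester should work because TMSOTf silylates the ester carbonyl, isobutene is lost with 2,6-lutidine taking the proton, and mild aqueous work-up hydrolyses silyl ester 15, so neither a strong protic acid (which could ionise the benzylic aryl ether) nor a long-lived tert-butyl cation (which could alkylate ring A) is present, and the aryl acetate and benzyl ether stay intact.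

Step 8
Reactants: 16 (3R)-3-(4-acetoxyphenyl)-3-{4-[2-(benzyloxy)benzyl]-3,5-dimethoxyphenoxy}propanoic acid
Product: 18 (2R)-2-(4-acetoxyphenyl)-6-[2-(benzyloxy)benzyl]-5,7-dimethoxychroman-4-one, via mixed anhydride 17 (not isolated)
Conditions: (CF3CO)2O (2 equiv), CH2Cl2, 0 °C → rt
Reagents that add atoms: none
Why: This is an intramolecular Friedel–Crafts acylation, the established way from 3-aryloxypropanoic acids to chroman-4-ones: (CF3CO)2O turns acid 16 into mixed anhydride 17, whose acyl carbon (as such or as the acylium ion) is attacked by ring A at the carbon ortho to the ether oxygen and para to a methoxy group, and loss of a proton from the arenium ion gives ketone 18 and CF3CO2H. Ring C closes as a six-membered ring by 6-exo attack of the ring A π-system on the acyl carbon, forming only the C4–C4a bond. No stereocentre is created; C2, set in step 6, lies outside the bonds that change and should keep its (R) configuration. Regiochemistry needs no control, because with O5 and O7 both methylated the two ortho carbons of the aryloxy ring (the future C4a and C8) are mirror images across the C8a–C6 axis, so only the 6-benzyl chromanone can form. Chemoselectivity for ring A over rings B and D follows from its three oxygen donors and from the fact that only ring A reaches the acyl carbon through a six-membered transition state. Acid ionisation of the benzylic C2–O1 bond, which would lead to racemate or chalcone, is held back by the electron-poor 4-acetoxyphenyl group, the low temperature and the small amount of CF3CO2H present in dilute CH2Cl2.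

Step 9
Reactants: 18 (2R)-2-(4-acetoxyphenyl)-6-[2-(benzyloxy)benzyl]-5,7-dimethoxychroman-4-one
Product: 20 (+)-methylphelligrin A [(2R)-5-hydroxy-6-(2-hydroxybenzyl)-2-(4-hydroxyphenyl)-7-methoxychroman-4-one], via 4′-acetate 19 (not isolated)
Conditions: BCl3 (5 equiv), C6HMe5, CH2Cl2, −78 → 0 °C; then MeOH, 0 °C → rt
Reagents that add atoms: none
Why: Lewis-acid ether cleavage followed by acid-catalysed transesterification should work because BCl3 removes the one O-benzyl group (the benzyl cation being captured by pentamethylbenzene) and, through boron chelation between O5 and the C4 carbonyl, cleaves only the 5-methyl ether while the unchelated 7-methoxy group stays; the HCl/MeOH formed on quenching with methanol then removes the aryl acetate without any base that could open ring C and racemise C2.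

Compound list
1 | 3,5-dimethoxyphenol | COc1cc(O)cc(OC)c1 | starting material
2 | (3,5-dimethoxyphenoxy)tri(propan-2-yl)silane | COc1cc(O[Si](C(C)C)(C(C)C)C(C)C)cc(OC)c1 | intermediate
3 | 2-(benzyloxy)benzaldehyde | O=Cc1ccccc1OCc1ccccc1 | starting material
4 | {2,6-dimethoxy-4-[tri(propan-2-yl)silyloxy]phenyl}lithium | [Li]c1c(OC)cc(O[Si](C(C)C)(C(C)C)C(C)C)cc1OC | intermediate (not isolated)
5 | rac-[2-(benzyloxy)phenyl]{2,6-dimethoxy-4-[tri(propan-2-yl)silyloxy]phenyl}methanol | COc1cc(O[Si](C(C)C)(C(C)C)C(C)C)cc(OC)c1C(O)c1ccccc1OCc1ccccc1 | intermediate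
6 | {4-[2-(benzyloxy)benzyl]-3,5-dimethoxyphenoxy}tri(propan-2-yl)silane | COc1cc(O[Si](C(C)C)(C(C)C)C(C)C)cc(OC)c1Cc1ccccc1OCc1ccccc1 | intermediate (not isolated)
7 | 4-[2-(benzyloxy)benzyl]-3,5-dimethoxyphenol | COc1cc(O)cc(OC)c1Cc1ccccc1OCc1ccccc1 | intermediate
8 | 4-(chlorocarbonyl)phenyl acetate | CC(=O)Oc1ccc(cc1)C(Cl)=O | starting material
9 | potassium 3-(tert-butoxy)-3-oxopropanoate | CC(C)(C)OC(=O)CC(=O)[O-].[K+] | starting material
10 | 2-(4-acetoxybenzoyl)-3-(tert-butoxy)-3-oxopropanoic acid (formed as its magnesium chelate, freed on acidification) | CC(=O)Oc1ccc(cc1)C(=O)C(C(O)=O)C(=O)OC(C)(C)C | intermediate (not isolated)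
11 | tert-butyl 3-(4-acetoxyphenyl)-3-oxopropanoate | CC(=O)Oc1ccc(cc1)C(=O)CC(=O)OC(C)(C)C | intermediate
12 | tert-butyl (3S)-3-(4-acetoxyphenyl)-3-hydroxypropanoate | CC(=O)Oc1ccc(cc1)[C@@H](O)CC(=O)OC(C)(C)C | intermediate
13 | [(1S)-1-(4-acetoxyphenyl)-3-(tert-butoxy)-3-oxopropoxy]triphenylphosphonium 4-[2-(benzyloxy)benzyl]-3,5-dimethoxyphenoxide | CC(=O)Oc1ccc(cc1)[C@@H](O[P+](c1ccccc1)(c1ccccc1)c1ccccc1)CC(=O)OC(C)(C)C.[O-]c1cc(OC)c(Cc2ccccc2OCc2ccccc2)c(OC)c1 | intermediate (not isolated)
14 | tert-butyl (3R)-3-(4-acetoxyphenyl)-3-{4-[2-(benzyloxy)benzyl]-3,5-dimethoxyphenoxy}propanoate | CC(C)(C)OC(=O)C[C@H](c1ccc(OC(C)=O)cc1)Oc1cc(OC)c(Cc2ccccc2OCc2ccccc2)c(OC)c1 | intermediate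
15 | trimethylsilyl (3R)-3-(4-acetoxyphenyl)-3-{4-[2-(benzyloxy)benzyl]-3,5-dimethoxyphenoxy}propanoate | C[Si](C)(C)OC(=O)C[C@H](c1ccc(OC(C)=O)cc1)Oc1cc(OC)c(Cc2ccccc2OCc2ccccc2)c(OC)c1 | intermediate (not isolated)
16 | (3R)-3-(4-acetoxyphenyl)-3-{4-[2-(benzyloxy)benzyl]-3,5-dimethoxyphenoxy}propanoic acid | OC(=O)C[C@H](c1ccc(OC(C)=O)cc1)Oc1cc(OC)c(Cc2ccccc2OCc2ccccc2)c(OC)c1 | intermediate
17 | (3R)-3-(4-acetoxyphenyl)-3-{4-[2-(benzyloxy)benzyl]-3,5-dimethoxyphenoxy}propanoic trifluoroacetic anhydride | O=C(OC(=O)C(F)(F)F)C[C@H](c1ccc(OC(C)=O)cc1)Oc1cc(OC)c(Cc2ccccc2OCc2ccccc2)c(OC)c1 | intermediate (not isolated)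
18 | (2R)-2-(4-acetoxyphenyl)-6-[2-(benzyloxy)benzyl]-5,7-dimethoxychroman-4-one | COc1cc2c(c(OC)c1Cc1ccccc1OCc1ccccc1)C(=O)C[C@H](c1ccc(OC(C)=O)cc1)O2 | intermediate
19 | (2R)-2-(4-acetoxyphenyl)-5-hydroxy-6-(2-hydroxybenzyl)-7-methoxychroman-4-one | COc1cc2c(c(O)c1Cc1ccccc1O)C(=O)C[C@H](c1ccc(OC(C)=O)cc1)O2 | intermediate (not isolated)
20 | (+)-methylphelligrin A, (2R)-5-hydroxy-6-(2-hydroxybenzyl)-2-(4-hydroxyphenyl)-7-methoxychroman-4-one | COc1cc2c(c(O)c1Cc1ccccc1O)C(=O)C[C@H](c1ccc(O)cc1)O2 | target

Total step count: 9. Longest linear sequence: 7 steps (1, 2, 3, 6, 7, 8, 9).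

Steps most likely to fail

Step 6. The activated β-hydroxy ester may eliminate to the cinnamate, the oxyphosphonium salt may partly ionise with erosion of enantiopurity, and acetyl may transfer from the aryl acetate to the aryloxide. The fallback sets out from 7 and returns at 16; it takes the acidifying ester out of the etherification. 4-Formylphenyl acetate is allylated enantioselectively (Ipc2B(allyl), −78 °C, the antipode that gives the (S)-carbinol, non-oxidative ethanolamine work-up) to (1S)-1-(4-acetoxyphenyl)but-3-en-1-ol F1. Mitsunobu coupling of F1 with 7 (PPh3, DIAD) should give, with inversion, 4-[(1R)-1-{4-[2-(benzyloxy)benzyl]-3,5-dimethoxyphenoxy}but-3-en-1-yl]phenyl acetate F2. Dihydroxylation (OsO4 cat., NMO) leads to 4-[(1R)-1-{4-[2-(benzyloxy)benzyl]-3,5-dimethoxyphenoxy}-3,4-dihydroxybutyl]phenyl acetate F3. NaIO4 cleavage gives 4-[(1R)-1-{4-[2-(benzyloxy)benzyl]-3,5-dimethoxyphenoxy}-3-oxopropyl]phenyl acetate F4, which is oxidised at once (NaClO2, NaH2PO4, 2-methyl-2-butene) to acid 16.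

Step 8. The benzylic C2–O1 bond may ionise or the activated acid may undergo β-elimination, giving chalcone-type material and loss of enantiopurity; ring A may also be C-trifluoroacetylated, or the closure may stall. The fallback sets out from 7 and returns at 18; it builds ring C in the reverse order and sets C2 last. Ortho-acetylation of 7 (Ac2O, BF3·OEt2; the two ortho carbons are again equivalent) gives 1-{3-[2-(benzyloxy)benzyl]-6-hydroxy-2,4-dimethoxyphenyl}ethan-1-one F5. Condensation with DMF dimethyl acetal gives (2E)-1-{3-[2-(benzyloxy)benzyl]-6-hydroxy-2,4-dimethoxyphenyl}-3-(dimethylamino)prop-2-en-1-one F6. Acid (HCl, CH2Cl2) closes F6 to 6-[2-(benzyloxy)benzyl]-5,7-dimethoxy-4H-chromen-4-one F7. Rhodium-catalysed asymmetric 1,4-addition of [4-(acetyloxy)phenyl]boronic acid ([RhOH(cod)]2 with an electron-poor chiral biaryl bisphosphine, the antipode that gives 2R) then delivers 18.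

Step 9. The two methyl ethers may not be fully discriminated, the Lewis acid may open ring C with racemisation, the benzyl cation may re-attack the electron-rich rings, and methanolysis of the acetate may be incomplete. The fallback sets out from 18 and returns at 19; it replaces the single global Lewis-acid operation by staged, orthogonal deprotection. Hydrogenolysis (H2, Pd/C, EtOAc, rt) removes the benzyl ether to give (2R)-2-(4-acetoxyphenyl)-6-(2-hydroxybenzyl)-5,7-dimethoxychroman-4-one F8. MgI2·OEt2 (THF, 50 °C) then cleaves only the chelated 5-methyl ether to give 19, and HCl in MeOH at rt converts 19 into 20 as in the second stage of step 9.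

Further compounds
F1 | step 6 | (1S)-1-(4-acetoxyphenyl)but-3-en-1-ol | CC(=O)Oc1ccc(cc1)[C@@H](O)CC=C
F2 | step 6 | 4-[(1R)-1-{4-[2-(benzyloxy)benzyl]-3,5-dimethoxyphenoxy}but-3-en-1-yl]phenyl acetate | C=CC[C@H](c1ccc(OC(C)=O)cc1)Oc1cc(OC)c(Cc2ccccc2OCc2ccccc2)c(OC)c1
F3 | step 6 | 4-[(1R)-1-{4-[2-(benzyloxy)benzyl]-3,5-dimethoxyphenoxy}-3,4-dihydroxybutyl]phenyl acetate (both C3 epimers) | OCC(O)C[C@H](c1ccc(OC(C)=O)cc1)Oc1cc(OC)c(Cc2ccccc2OCc2ccccc2)c(OC)c1
F4 | step 6 | 4-[(1R)-1-{4-[2-(benzyloxy)benzyl]-3,5-dimethoxyphenoxy}-3-oxopropyl]phenyl acetate | O=CC[C@H](c1ccc(OC(C)=O)cc1)Oc1cc(OC)c(Cc2ccccc2OCc2ccccc2)c(OC)c1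
F5 | step 8 | 1-{3-[2-(benzyloxy)benzyl]-6-hydroxy-2,4-dimethoxyphenyl}ethan-1-one | CC(=O)c1c(O)cc(OC)c(Cc2ccccc2OCc2ccccc2)c1OC
F6 | step 8 | (2E)-1-{3-[2-(benzyloxy)benzyl]-6-hydroxy-2,4-dimethoxyphenyl}-3-(dimethylamino)prop-2-en-1-one | CN(C)/C=C/C(=O)c1c(O)cc(OC)c(Cc2ccccc2OCc2ccccc2)c1OC
F7 | step 8 | 6-[2-(benzyloxy)benzyl]-5,7-dimethoxy-4H-chromen-4-one | COc1cc2occc(=O)c2c(OC)c1Cc1ccccc1OCc1ccccc1
F8 | step 9 | (2R)-2-(4-acetoxyphenyl)-6-(2-hydroxybenzyl)-5,7-dimethoxychroman-4-one | COc1cc2c(c(OC)c1Cc1ccccc1O)C(=O)C[C@H](c1ccc(OC(C)=O)cc1)O2
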